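The route rests on disconnecting the C2–Cα bond between the chromone and its 2-arylethyl chain. In 6,7-dimethoxychromone, C2 of the pyranone ring (ring C) is an unsubstituted β-carbon of the vinylogous ester O1–C2=C3–C4=O, so it should accept the whole side chain as a carbon nucleophile. One copper-catalysed 1,4-addition of a benzyl-protected 2-arylethyl Grignard reagent, run with chlorotrimethylsilane, should forge that bond and lock the enolate as a 4-silyloxy-2H-chromene, the handle for palladium dehydrogenation back to the chromone. The precursors are the parent chromone (from a 2-hydroxyacetophenone) and the Grignard reagent made from O-benzyl homovanillyl bromide; hydrogenolysis then frees the phenol.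

Key step: step 5

Assumption: the stereocentre formed at C2 in step 5 is removed again in step 6, so compound 11 is made as the racemate without a chiral ligand; the Grignard solution 9 is titrated and used directly.

Step 1
Reactants: 1 1-(2-hydroxy-4,5-dimethoxyphenyl)ethanone; 2 N,N-dimethylformamide dimethyl acetal
Product: 4 6,7-dimethoxy-4H-chromen-4-one, via enaminone 3 (not isolated)
Conditions: DMF-DMA (2 equiv), toluene, 100 °C; concentrate; then conc. HCl, CH2Cl2, 40 °C
Reagents that add atoms: N,N-dimethylformamide dimethyl acetal (2), COC(OC)N(C)C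
Why: Condensation of the acetyl methyl group with the amide acetal should give the push-pull enaminone 3, and acid then drives addition of the phenol oxygen to the β-carbon with loss of dimethylamine, the standard enaminone route from 2-hydroxyacetophenones to chromones unsubstituted at C2 and C3.

Step 2
Reactants: 5 2-(4-hydroxy-3-methoxyphenyl)ethanol; 6 benzyl bromide
Product: 7 2-[4-(benzyloxy)-3-methoxyphenyl]ethanol
Conditions: BnBr (1.1 equiv), K2CO3, acetone, reflux
Reagents that add atoms: benzyl bromide (6), BrCc1ccccc1
Why: Williamson ether synthesis in which K2CO3 deprotonates only the phenol, so the phenoxide is benzylated while the much less acidic primary alcohol stays free.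

Step 3
Reactants: 7 2-[4-(benzyloxy)-3-methoxyphenyl]ethanol
Product: 8 1-(benzyloxy)-4-(2-bromoethyl)-2-methoxybenzene
Conditions: CBr4, PPh3, CH2Cl2, 0 °C to rt
Reagents that add atoms: tetrabromomethane, BrC(Br)(Br)Br
Why: Appel reaction, in which the alkoxyphosphonium ion of the primary alcohol is displaced by bromide in an SN2 step under neutral conditions that leave the benzyl and methyl ethers untouched.

Step 4
Reactants: 8 1-(benzyloxy)-4-(2-bromoethyl)-2-methoxybenzene
Product: 9 2-[4-(benzyloxy)-3-methoxyphenyl]ethylmagnesium bromide (THF solution)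
Conditions: Mg turnings (I2-activated), THF, 35–40 °C, slow addition of 8
Reagents that add atoms: magnesium, [Mg]
Why: Grignard formation by insertion of magnesium into the primary C–Br bond; the aryl ethers are inert to the reagent, and slow addition at moderate dilution should limit Wurtz coupling.

Step 5
Reactants: 4 6,7-dimethoxy-4H-chromen-4-one; 9 2-[4-(benzyloxy)-3-methoxyphenyl]ethylmagnesium bromide; 10 chlorotrimethylsilane
Product: 11 racemic 2-{2-[4-(benzyloxy)-3-methoxyphenyl]ethyl}-6,7-dimethoxy-4-(trimethylsilyloxy)-2H-chromene
Conditions: CuBr·SMe2 (10 mol%), TMSCl (2 equiv), 9 (1.5 equiv, slow addition), THF, −78 to −40 °C; then Et3N, pentane, cold aq. NaHCO3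
Reagents that add atoms: chlorotrimethylsilane (10), C[Si](C)(C)Cl
Why: Transmetalation of 9 to CuBr·SMe2 should give a monovalent alkylcopper species that binds C2=C3 of 4 as a π-complex, adds at C2 to a trivalent copper enolate and reductively eliminates to form the C2–Cα bond, while chlorotrimethylsilane captures the enolate oxygen as silyl enol ether 11 and returns copper to the cycle. The closest known reaction type is the chlorosilane-accelerated copper-catalysed conjugate addition of Grignard reagents to enones and chromones. No ring is closed. The new stereocentre at C2 has no controlling element and should form as the racemate, which is acceptable because step 6 removes it. The step needs 1,4- over 1,2-selectivity and an intact pyran ring: the soft organocopper nucleophile, the unhindered C2–H position and the low temperature favour attack at C2, and O-silylation both activates the electron-rich dimethoxy acceptor and keeps the enolate from expelling the O1 phenoxide by β-elimination. The benzyl and methyl ethers are inert under these conditions.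

Step 6
Reactants: 11 racemic 2-{2-[4-(benzyloxy)-3-methoxyphenyl]ethyl}-6,7-dimethoxy-4-(trimethylsilyloxy)-2H-chromene
Product: 12 2-{2-[4-(benzyloxy)-3-methoxyphenyl]ethyl}-6,7-dimethoxy-4H-chromen-4-one
Conditions: Pd(OAc)2 (1.1 equiv), MeCN, rt (crude 11 used directly)
Reagents that add atoms: none
Why: Saegusa–Ito oxidation, in which divalent palladium replaces silicon to give a C3-palladated ketone (oxa-π-allyl) and β-hydride elimination of the single C2 hydrogen restores the conjugated C2=C3 bond of the pyranone, erasing the C2 stereocentre.

Step 7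
Reactants: 12 2-{2-[4-(benzyloxy)-3-methoxyphenyl]ethyl}-6,7-dimethoxy-4H-chromen-4-one
Product: 13 2-[2-(4-hydroxy-3-methoxyphenyl)ethyl]-6,7-dimethoxy-4H-chromen-4-one (target)
Conditions: H2 (1 atm), Pd/C (10 wt% palladium on carbon), EtOAc–MeOH, rt
Reagents that add atoms: none
Why: Catalytic hydrogenolysis of the benzyl aryl ether; the C2=C3 bond belongs to a vinylogous ester in the pyranone ring and should be reduced far more slowly than the benzylic C–O bond is cleaved under one atmosphere of hydrogen at room temperature.

Compound list
1 | 1-(2-hydroxy-4,5-dimethoxyphenyl)ethanone | CC(=O)c1cc(OC)c(OC)cc1O | starting material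
2 | N,N-dimethylformamide dimethyl acetal | COC(OC)N(C)C | starting material
3 | (E)-3-(dimethylamino)-1-(2-hydroxy-4,5-dimethoxyphenyl)prop-2-en-1-one | CN(C)/C=C/C(=O)c1cc(OC)c(OC)cc1O | intermediate
4 | 6,7-dimethoxy-4H-chromen-4-one | COc1cc2occc(=O)c2cc1OC | intermediate
5 | 2-(4-hydroxy-3-methoxyphenyl)ethanol | COc1cc(CCO)ccc1O | starting material
6 | benzyl bromide | BrCc1ccccc1 | starting material
7 | 2-[4-(benzyloxy)-3-methoxyphenyl]ethanol | COc1cc(CCO)ccc1OCc1ccccc1 | intermediate
8 | 1-(benzyloxy)-4-(2-bromoethyl)-2-methoxybenzene | COc1cc(CCBr)ccc1OCc1ccccc1 | intermediate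
9 | 2-[4-(benzyloxy)-3-methoxyphenyl]ethylmagnesium bromide | COc1cc(CC[Mg]Br)ccc1OCc1ccccc1 | intermediate
10 | chlorotrimethylsilane | C[Si](C)(C)Cl | starting material
11 | racemic 2-{2-[4-(benzyloxy)-3-methoxyphenyl]ethyl}-6,7-dimethoxy-4-(trimethylsilyloxy)-2H-chromene (C2 unassigned, both enantiomers) | COc1cc(CCC2C=C(O[Si](C)(C)C)c3cc(OC)c(OC)cc3O2)ccc1OCc1ccccc1 | intermediate
12 | 2-{2-[4-(benzyloxy)-3-methoxyphenyl]ethyl}-6,7-dimethoxy-4H-chromen-4-one | COc1cc(CCc2cc(=O)c3cc(OC)c(OC)cc3o2)ccc1OCc1ccccc1 | intermediate
13 | 2-[2-(4-hydroxy-3-methoxyphenyl)ethyl]-6,7-dimethoxy-4H-chromen-4-one (no stereocentre) | COc1cc(CCc2cc(=O)c3cc(OC)c(OC)cc3o2)ccc1O | target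

Total step count: 7. Longest linear sequence: 6 steps (steps 2, 3, 4, 5, 6, 7 from compound 5).

Steps most likely to fail

1. Step 5. The Grignard reagent may attack the C4 carbonyl directly, the metal enolate may open the pyran ring by β-elimination before silicon traps it, or addition to the electron-rich acceptor may stall. The fallback builds the side chain by condensation instead of conjugate addition; it sets out from compound 1 and comes back at compound 13.
   - Claisen condensation of 1 with ethyl acetate (NaH, THF) should give 1-(2-hydroxy-4,5-dimethoxyphenyl)butane-1,3-dione F1.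
   - Cyclodehydration (H2SO4, AcOH) should give 6,7-dimethoxy-2-methyl-4H-chromen-4-one F2.
   - Vinylogous aldol condensation of the C2 methyl group with commercial 4-(benzyloxy)-3-methoxybenzaldehyde (NaOEt, EtOH) should give (E)-2-{2-[4-(benzyloxy)-3-methoxyphenyl]ethenyl}-6,7-dimethoxy-4H-chromen-4-one F3.
   - Hydrogenation over Pd/C should saturate the exocyclic alkene and cleave the benzyl ether in one operation, giving target 13.

2. Step 6. The trimethylsilyl group may be lost to adventitious acid or moisture before palladation, leaving the saturated ketone, or turnover may stop as palladium metal precipitates. The fallback sets out from compound 11 and comes back at compound 12.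
   - Deliberate hydrolysis of 11 (1 M HCl, THF) should give racemic 2-{2-[4-(benzyloxy)-3-methoxyphenyl]ethyl}-6,7-dimethoxychroman-4-one F4.
   - Dehydrogenation by α-iodination and loss of HI (I2, DMSO, about 110 °C) should then give 12.

3. Step 4. Wurtz-type homocoupling of the primary bromide at the metal surface, or failure of the insertion to start, may erode the Grignard titre. The fallback makes the organometallic by halogen–metal exchange; it sets out from compound 8 and comes back at compound 9.
   - Finkelstein exchange (NaI, acetone) should give 1-(benzyloxy)-4-(2-iodoethyl)-2-methoxybenzene F5.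
   - Iodine–lithium exchange (t-BuLi, 2 equiv, Et2O–pentane, −78 °C) should give 2-[4-(benzyloxy)-3-methoxyphenyl]ethyllithium F6.
   - Transmetalation with MgBr2·OEt2 should give 9.

Further compounds
F1 | step 5 | 1-(2-hydroxy-4,5-dimethoxyphenyl)butane-1,3-dione | CC(=O)CC(=O)c1cc(OC)c(OC)cc1O
F2 | step 5 | 6,7-dimethoxy-2-methyl-4H-chromen-4-one | Cc1cc(=O)c2cc(OC)c(OC)cc2o1
F3 | step 5 | (E)-2-{2-[4-(benzyloxy)-3-methoxyphenyl]ethenyl}-6,7-dimethoxy-4H-chromen-4-one | COc1cc(/C=C/c2cc(=O)c3cc(OC)c(OC)cc3o2)ccc1OCc1ccccc1
F4 | step 6 | racemic 2-{2-[4-(benzyloxy)-3-methoxyphenyl]ethyl}-6,7-dimethoxychroman-4-one | COc1cc(CCC2CC(=O)c3cc(OC)c(OC)cc3O2)ccc1OCc1ccccc1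
F5 | step 4 | 1-(benzyloxy)-4-(2-iodoethyl)-2-methoxybenzene | COc1cc(CCI)ccc1OCc1ccccc1
F6 | step 4 | 2-[4-(benzyloxy)-3-methoxyphenyl]ethyllithium | [Li]CCc1ccc(OCc2ccccc2)c(OC)c1
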